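**Plan**
- Numbering of the target (7-oxabicyclo[4.1.0]heptane): C1 methyl-bearing oxirane carbon, C2 ketone, C3 isovalerate carbon, C4 side-chain carbon, C5 CH2, C6 oxirane CH.
- Cuts: the O–O–C bond of the hydroperoxide (ene reaction); the side-chain C(=CH2)–C(=O) bond (alkenyl iodide + aldehyde); the oxirane C–O bonds; the ring bond C2–C3; the C1=C6 alkene (olefination); the C4–alkenyl bond (conjugate addition).
- Forward: butenolide → C4 alkenyl group → Z-enoate → Z-dialdehyde → six-membered ring → oxirane ring → side chain → hydroperoxide.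
- Enabling feature: C2 (C=O) and C3 (CH–O) are an acyloin inside the six-membered ring, and without the oxirane oxygen C2 is also the carbonyl carbon of a C1=C6 enal, so C2 can act as an acyl-anion equivalent towards a C3 aldehyde.
- Stereochemistry: C4 from ligand-controlled rhodium addition; C3 set trans to C4 in the ring closure; C1/C6 from Luche reduction followed by hydroxyl-directed epoxidation; E-alkene from the ene reaction.

Key step: step 7

Remarks on the chemistry: read from the SMILES, the C4 side chain and the oxirane oxygen are cis and the C3 ester is trans to both. Compound 6 (anomers) and compound 19 (side-chain carbinol epimers) are carried as mixtures because these centres are removed later; their SMILES leave them open. The facial sense of (S)-BINAP in step 2 is assigned by analogy with cyclic enones.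

**Step 1**
Reactants: 1 (1-bromoethenyl)trimethylsilane
Product: 3 4,4,5,5-tetramethyl-2-[1-(trimethylsilyl)ethenyl]-1,3,2-dioxaborolane, via alkenylmagnesium bromide 2 (not isolated)
Conditions: Mg, THF, reflux; then 2-isopropoxy-4,4,5,5-tetramethyl-1,3,2-dioxaborolane, −78 to 23 °C; aq. NH4Cl
Reagents that add atoms: 2-isopropoxy-4,4,5,5-tetramethyl-1,3,2-dioxaborolane, CC(C)OB1OC(C)(C)C(C)(C)O1; magnesium, [Mg] (kept only in 2)
Why: Magnesium insertion into the alkenyl bromide and borylation of the Grignard reagent with an alkoxyboronate is the standard route to alkenyl pinacol boronates.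

**Step 2**
Reactants: 3 4,4,5,5-tetramethyl-2-[1-(trimethylsilyl)ethenyl]-1,3,2-dioxaborolane; 4 furan-2(5H)-one
Product: 5 (4R)-4-[1-(trimethylsilyl)ethenyl]oxolan-2-one
Conditions: [Rh(OH)(C8H12)]2 (2.5 mol%), (S)-2,2'-bis(diphenylphosphino)-1,1'-binaphthyl (5.5 mol%), 1,4-dioxane/H2O 10:1, 50 °C
Reagents that add atoms: none
Why: In this Hayashi–Miyaura asymmetric 1,4-addition the alkenylrhodium species should add to the butenolide enantioface selected by the (S)-ligand (the sense that gives 3S products from cyclohex-2-enone corresponds to 4R here), which sets the carbon that becomes C4 of the target.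

**Step 3**
Reactants: 5 (4R)-4-[1-(trimethylsilyl)ethenyl]oxolan-2-one
Product: 6 (4R)-4-[1-(trimethylsilyl)ethenyl]oxolan-2-ol (anomer mixture)
Conditions: i-Bu2AlH (1.1 equiv), CH2Cl2, −78 °C; aq. potassium sodium tartrate
Reagents that add atoms: none
Why: Partial reduction of a lactone stops at the lactol at −78 °C because the aluminium hemiacetal is stable until work-up.

**Step 4**
Reactants: 6 (4R)-4-[1-(trimethylsilyl)ethenyl]oxolan-2-ol; 7 ethyl 2-[bis(2,2,2-trifluoroethoxy)phosphoryl]propanoate
Product: 8 ethyl (2Z,5R)-6-hydroxy-2-methyl-5-[1-(trimethylsilyl)ethenyl]hex-2-enoate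
Conditions: 7 (2.5 equiv), KN(SiMe3)2, 18-crown-6, THF, −78 °C; then 6, −78 to −40 °C; aq. NH4Cl at −78 °C
Reagents that add atoms: none
Why: Still–Gennari olefination of the open hydroxy-aldehyde form should give the Z-trisubstituted enoate, because the trifluoroethyl phosphonate adduct eliminates fast and irreversibly, and the cold quench limits oxa-Michael closure of the freed alkoxide.

**Step 5**
Reactants: 8 ethyl (2Z,5R)-6-hydroxy-2-methyl-5-[1-(trimethylsilyl)ethenyl]hex-2-enoate
Product: 9 (2Z,5R)-2-methyl-5-[1-(trimethylsilyl)ethenyl]hex-2-ene-1,6-diol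
Conditions: i-Bu2AlH (3.5 equiv), CH2Cl2, −78 to −20 °C; aq. potassium sodium tartrate
Reagents that add atoms: none
Why: 1,2-Reduction of the unsaturated ester gives the allylic alcohol with the alkene geometry unchanged.

**Step 6**
Reactants: 9 (2Z,5R)-2-methyl-5-[1-(trimethylsilyl)ethenyl]hex-2-ene-1,6-diol
Product: 10 (2Z,5R)-2-methyl-5-[1-(trimethylsilyl)ethenyl]hex-2-enedial
Conditions: Dess–Martin periodinane (2.6 equiv), NaHCO3, CH2Cl2, 0 °C; filtered and used at once
Reagents that add atoms: none
Why: Buffered Dess–Martin oxidation converts both primary alcohols to aldehydes under non-basic conditions that should preserve the Z-enal and the α-stereocenter.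

**Step 7**
Reactants: 10 (2Z,5R)-2-methyl-5-[1-(trimethylsilyl)ethenyl]hex-2-enedial; 11 3-methylbutanoic anhydride
Product: 13 (1S,6R)-3-methyl-2-oxo-6-[1-(trimethylsilyl)ethenyl]cyclohex-3-en-1-yl 3-methylbutanoate, via hydroxy enone 12 (not isolated)
Conditions: 2-mesityl-6,7-dihydro-5H-pyrrolo[2,1-c][1,2,4]triazol-2-ium chloride (10 mol%), i-Pr2NEt (20 mol%), toluene (0.02 M), 23 °C; then 11 (1.5 equiv), 4-(dimethylamino)pyridine (10 mol%), Et3N, 0 °C
Reagents that add atoms: none
Why: The triazolylidene released from the salt adds to the C1 enal carbonyl of 10, proton transfer gives the conjugated acyl-anion equivalent (Breslow intermediate), its C1 attacks the C6 aldehyde carbon, and loss of the carbene leaves acyloin 12, which the anhydride esterifies in the same flask. The closest known reaction type is the carbene-catalysed crossed benzoin cyclisation of 1,6-dialdehydes to 2-hydroxycyclohexanones. The six-membered carbocycle closes in a 6-exo-trig mode, with the Z-alkene holding C1 within reach of C6. The new C6 stereocenter is controlled by the C5 stereocenter, since a chair-like transition state with the C5 substituent equatorial and the reversibility of the benzoin addition both lead to the trans-diequatorial hydroxy ketone. The step needs donor/acceptor regioselectivity, which is secured because the N-mesityl carbene converts the enal far more readily than the hindered α-branched C6 aldehyde and because reversible addition drains into the conjugated, hydrogen-bonded α'-hydroxy enone. The β-carbon (homoenolate) pathway cannot close a ring, since it would be four-membered, and the aprotic, weakly basic, dilute medium limits β-protonation, epimerisation at C5 and oligomerisation.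

**Step 8**
Reactants: 13 (1S,6R)-3-methyl-2-oxo-6-[1-(trimethylsilyl)ethenyl]cyclohex-3-en-1-yl 3-methylbutanoate
Product: 14 (1S,6R)-6-(1-iodoethenyl)-3-methyl-2-oxocyclohex-3-en-1-yl 3-methylbutanoate
Conditions: N-iodosuccinimide (1.3 equiv), (CF3)2CHOH, 0 °C, dark
Reagents that add atoms: N-iodosuccinimide, O=C1CCC(=O)N1I
Why: Ipso-iododesilylation should occur only at the electron-rich alkenylsilane, by iodonium attack and loss of the silyl group, while the electron-poor enone alkene is left alone.

**Step 9**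
Reactants: 14 (1S,6R)-6-(1-iodoethenyl)-3-methyl-2-oxocyclohex-3-en-1-yl 3-methylbutanoate
Product: 15 (1S,2S,6R)-2-hydroxy-6-(1-iodoethenyl)-3-methylcyclohex-3-en-1-yl 3-methylbutanoate
Conditions: NaBH4, CeCl3·7H2O, MeOH, −78 °C; aq. NH4Cl
Reagents that add atoms: none
Why: Luche 1,2-reduction with axial hydride delivery should give the equatorial allylic alcohol cis to the iodoalkenyl substituent and trans to the ester (as in carvone to cis-carveol), which is needed because direct alkaline epoxidation of the enone would be expected to place oxygen trans to that substituent.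

**Step 10**
Reactants: 15 (1S,2S,6R)-2-hydroxy-6-(1-iodoethenyl)-3-methylcyclohex-3-en-1-yl 3-methylbutanoate
Product: 16 (1R,2R,3S,4R,6S)-2-hydroxy-4-(1-iodoethenyl)-1-methyl-7-oxabicyclo[4.1.0]heptan-3-yl 3-methylbutanoate
Conditions: VO(acac)2 (acac = C5H7O2, 5 mol%), t-BuOOH (1.5 equiv, decane), CH2Cl2, 0 to 23 °C
Reagents that add atoms: tert-butyl hydroperoxide, CC(C)(C)OO
Why: Hydroxyl-directed vanadium-catalysed epoxidation delivers oxygen to the ring alkene on the face of the allylic hydroxyl, which sets both oxirane carbons cis to the C4 substituent and leaves the iodoalkene untouched.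

**Step 11**
Reactants: 17 4-methylpent-3-en-1-ol
Product: 18 4-methylpent-3-enal
Conditions: Dess–Martin periodinane, NaHCO3, CH2Cl2, 0 °C; used as a cold solution
Reagents that add atoms: none
Why: Buffered Dess–Martin oxidation gives the β,γ-unsaturated aldehyde without moving the alkene into conjugation.

**Step 12**
Reactants: 16 (1R,2R,3S,4R,6S)-2-hydroxy-4-(1-iodoethenyl)-1-methyl-7-oxabicyclo[4.1.0]heptan-3-yl 3-methylbutanoate; 18 4-methylpent-3-enal
Product: 19 (1R,2R,3S,4S,6S)-2-hydroxy-4-(3-hydroxy-6-methylhepta-1,5-dien-2-yl)-1-methyl-7-oxabicyclo[4.1.0]heptan-3-yl 3-methylbutanoate (epimers at the side-chain carbinol)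
Conditions: CrCl2 (6 equiv), NiCl2 (2 mol%), 18 (3 equiv), DMF, 23 °C
Reagents that add atoms: none
Why: The Nozaki–Hiyama–Kishi reaction forms an alkenylchromium reagent that adds only to the aldehyde and tolerates the free hydroxyl, the oxirane and the ester.

**Step 13**
Reactants: 19 (1R,2R,3S,4S,6S)-2-hydroxy-4-(3-hydroxy-6-methylhepta-1,5-dien-2-yl)-1-methyl-7-oxabicyclo[4.1.0]heptan-3-yl 3-methylbutanoate
Product: 20 (1S,3S,4S,6S)-1-methyl-4-(6-methyl-3-oxohepta-1,5-dien-2-yl)-2-oxo-7-oxabicyclo[4.1.0]heptan-3-yl 3-methylbutanoate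
Conditions: Dess–Martin periodinane (3 equiv), NaHCO3, CH2Cl2, 0 to 23 °C
Reagents that add atoms: none
Why: Neutral Dess–Martin oxidation of both secondary alcohols gives the epoxy ketone and the side-chain enone at once, without conjugating the β,γ-alkene or epimerising the acyloxy carbon.

**Step 14**
Reactants: 20 (1S,3S,4S,6S)-1-methyl-4-(6-methyl-3-oxohepta-1,5-dien-2-yl)-2-oxo-7-oxabicyclo[4.1.0]heptan-3-yl 3-methylbutanoate
Product: 21 (1S,3S,4S,6S)-4-[(4E)-6-hydroperoxy-6-methyl-3-oxohepta-1,4-dien-2-yl]-1-methyl-2-oxo-7-oxabicyclo[4.1.0]heptan-3-yl 3-methylbutanoate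
Conditions: O2, visible light, 5,10,15,20-tetraphenylporphyrin (1 mol%), CH2Cl2, −20 °C; non-reductive work-up
Reagents that add atoms: dioxygen, O=O
Why: In the Schenck ene reaction singlet oxygen should attack only the electron-rich trisubstituted alkene and abstract a hydrogen from the CH2 flanked by the carbonyl, giving the tertiary hydroperoxide with a conjugated E-alkene.

**Compound list**
1 | (1-bromoethenyl)trimethylsilane | C=C(Br)[Si](C)(C)C | starting material
2 | [1-(trimethylsilyl)ethenyl]magnesium bromide | C=C([Mg]Br)[Si](C)(C)C | intermediate (not isolated)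
3 | 4,4,5,5-tetramethyl-2-[1-(trimethylsilyl)ethenyl]-1,3,2-dioxaborolane | C=C([Si](C)(C)C)B1OC(C)(C)C(C)(C)O1 | intermediate
4 | furan-2(5H)-one | O=C1C=CCO1 | starting material
5 | (4R)-4-[1-(trimethylsilyl)ethenyl]oxolan-2-one | C=C([Si](C)(C)C)[C@@H]1CC(=O)OC1 | intermediate
6 | (4R)-4-[1-(trimethylsilyl)ethenyl]oxolan-2-ol | C=C([Si](C)(C)C)[C@@H]1CC(O)OC1 | intermediate
7 | ethyl 2-[bis(2,2,2-trifluoroethoxy)phosphoryl]propanoate | CCOC(=O)C(C)P(=O)(OCC(F)(F)F)OCC(F)(F)F | starting material
8 | ethyl (2Z,5R)-6-hydroxy-2-methyl-5-[1-(trimethylsilyl)ethenyl]hex-2-enoate | C=C([Si](C)(C)C)[C@@H](CO)C/C=C(/C)C(=O)OCC | intermediate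
9 | (2Z,5R)-2-methyl-5-[1-(trimethylsilyl)ethenyl]hex-2-ene-1,6-diol | C=C([Si](C)(C)C)[C@@H](CO)C/C=C(/C)CO | intermediate
10 | (2Z,5R)-2-methyl-5-[1-(trimethylsilyl)ethenyl]hex-2-enedial | C=C([Si](C)(C)C)[C@@H](C=O)C/C=C(/C)C=O | intermediate
11 | 3-methylbutanoic anhydride | CC(C)CC(=O)OC(=O)CC(C)C | starting material
12 | (5R,6S)-6-hydroxy-2-methyl-5-[1-(trimethylsilyl)ethenyl]cyclohex-2-en-1-one | C=C([Si](C)(C)C)[C@@H]1CC=C(C)C(=O)[C@H]1O | intermediate (not isolated)
13 | (1S,6R)-3-methyl-2-oxo-6-[1-(trimethylsilyl)ethenyl]cyclohex-3-en-1-yl 3-methylbutanoate | C=C([Si](C)(C)C)[C@@H]1CC=C(C)C(=O)[C@H]1OC(=O)CC(C)C | intermediate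
14 | (1S,6R)-6-(1-iodoethenyl)-3-methyl-2-oxocyclohex-3-en-1-yl 3-methylbutanoate | C=C(I)[C@@H]1CC=C(C)C(=O)[C@H]1OC(=O)CC(C)C | intermediate
15 | (1S,2S,6R)-2-hydroxy-6-(1-iodoethenyl)-3-methylcyclohex-3-en-1-yl 3-methylbutanoate | C=C(I)[C@@H]1CC=C(C)[C@H](O)[C@H]1OC(=O)CC(C)C | intermediate
16 | (1R,2R,3S,4R,6S)-2-hydroxy-4-(1-iodoethenyl)-1-methyl-7-oxabicyclo[4.1.0]heptan-3-yl 3-methylbutanoate | C=C(I)[C@@H]1C[C@@H]2O[C@]2(C)[C@H](O)[C@H]1OC(=O)CC(C)C | intermediate
17 | 4-methylpent-3-en-1-ol | CC(C)=CCCO | starting material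
18 | 4-methylpent-3-enal | CC(C)=CCC=O | intermediate
19 | (1R,2R,3S,4S,6S)-2-hydroxy-4-(3-hydroxy-6-methylhepta-1,5-dien-2-yl)-1-methyl-7-oxabicyclo[4.1.0]heptan-3-yl 3-methylbutanoate | C=C(C(O)CC=C(C)C)[C@@H]1C[C@@H]2O[C@]2(C)[C@H](O)[C@H]1OC(=O)CC(C)C | intermediate
20 | (1S,3S,4S,6S)-1-methyl-4-(6-methyl-3-oxohepta-1,5-dien-2-yl)-2-oxo-7-oxabicyclo[4.1.0]heptan-3-yl 3-methylbutanoate | C=C(C(=O)CC=C(C)C)[C@@H]1C[C@@H]2O[C@]2(C)C(=O)[C@H]1OC(=O)CC(C)C | intermediate
21 | (1S,3S,4S,6S)-4-[(4E)-6-hydroperoxy-6-methyl-3-oxohepta-1,4-dien-2-yl]-1-methyl-2-oxo-7-oxabicyclo[4.1.0]heptan-3-yl 3-methylbutanoate | C=C(C(=O)/C=C/C(C)(C)OO)[C@@H]1C[C@@H]2O[C@]2(C)C(=O)[C@H]1OC(=O)CC(C)C | target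

Total step count: 14. Longest linear sequence: 13 steps (steps 1–10 and 12–14, from compound 1).

**Steps most likely to fail**

1. Step 7. The basic carbene medium may epimerise C5 or isomerise the Z-enal to the E-enal before ring closure, the enal-derived intermediate may be diverted into β-protonation, or the regioisomeric acyloin may persist. The fallback sets out from 10 and returns at 13. Dialdehyde 10 would be cyclised by reductive pinacol coupling with SmI2 (THF, t-BuOH, −78 °C), a fast non-basic ketyl–carbonyl coupling that forms the same ring bond, to (1S,6R)-3-methyl-6-[1-(trimethylsilyl)ethenyl]cyclohex-3-ene-1,2-diol F1 (configuration at C2 immaterial). MnO2 in CH2Cl2 would then oxidise only the allylic hydroxyl to give 12, and acylation with 11 (4-(dimethylamino)pyridine, Et3N) gives 13.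

2. Step 14. Hydrogen abstraction may occur at a methyl group instead of the methylene (regioisomeric secondary hydroperoxide), or the hydroperoxide may decompose during the reaction. The fallback sets out from 16 and returns at 21. Compound 16 would be coupled with prop-2-enal (CrCl2, NiCl2 catalyst, DMF) to (1R,2R,3S,4S,6S)-2-hydroxy-4-(3-hydroxypenta-1,4-dien-2-yl)-1-methyl-7-oxabicyclo[4.1.0]heptan-3-yl 3-methylbutanoate F2. Separately, 2-methylbut-3-en-2-ol would be converted with aqueous H2O2 and catalytic H2SO4 into 2-methylbut-3-en-2-yl hydroperoxide F3 and protected with 2-methoxypropene (pyridinium p-toluenesulfonate) as 3-[(2-methoxypropan-2-yl)peroxy]-3-methylbut-1-ene F4. Cross-metathesis of F2 with F4 (second-generation Hoveyda–Grubbs catalyst, CH2Cl2, 40 °C) would give the E-alkene peroxyketal diol F5. Dess–Martin oxidation of both carbinols would give the diketone peroxyketal F6, and aqueous acetic acid in THF would release the hydroperoxide 21. The peroxide carbon is thus fixed by the building block and not by the ene regiochemistry.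

3. Step 2. The hindered α-silyl alkenyl group may transmetalate or insert slowly, protodeboronation may compete, and enantioface control may be insufficient. The fallback sets out from 1 and returns at 5. Grignard reagent 2, made from 1 as in step 1, would be added (CuBr·SMe2, THF, −78 °C) to commercial (5R)-5-{[(1R,2S,5R)-5-methyl-2-(propan-2-yl)cyclohexyl]oxy}furan-2(5H)-one. The acetal substituent directs the alkenyl group to the opposite face and gives (4R,5R)-5-{[(1R,2S,5R)-5-methyl-2-(propan-2-yl)cyclohexyl]oxy}-4-[1-(trimethylsilyl)ethenyl]oxolan-2-one F7. NaBH4 in aqueous KOH/ethanol followed by acidification would reduce the masked aldehyde, release the auxiliary alcohol and close lactone 5.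

**Further compounds**
F1 | step 7 | (1S,6R)-3-methyl-6-[1-(trimethylsilyl)ethenyl]cyclohex-3-ene-1,2-diol | C=C([Si](C)(C)C)[C@@H]1CC=C(C)C(O)[C@H]1O
F2 | step 14 | (1R,2R,3S,4S,6S)-2-hydroxy-4-(3-hydroxypenta-1,4-dien-2-yl)-1-methyl-7-oxabicyclo[4.1.0]heptan-3-yl 3-methylbutanoate | C=C(C(O)C=C)[C@@H]1C[C@@H]2O[C@]2(C)[C@H](O)[C@H]1OC(=O)CC(C)C
F3 | step 14 | 2-methylbut-3-en-2-yl hydroperoxide | C=CC(C)(C)OO
F4 | step 14 | 3-[(2-methoxypropan-2-yl)peroxy]-3-methylbut-1-ene | C=CC(C)(C)OOC(C)(C)OC
F5 | step 14 | (1R,2R,3S,4S,6S)-2-hydroxy-4-{(4E)-3-hydroxy-6-[(2-methoxypropan-2-yl)peroxy]-6-methylhepta-1,4-dien-2-yl}-1-methyl-7-oxabicyclo[4.1.0]heptan-3-yl 3-methylbutanoate | C=C(C(O)/C=C/C(C)(C)OOC(C)(C)OC)[C@@H]1C[C@@H]2O[C@]2(C)[C@H](O)[C@H]1OC(=O)CC(C)C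
F6 | step 14 | (1S,3S,4S,6S)-4-{(4E)-6-[(2-methoxypropan-2-yl)peroxy]-6-methyl-3-oxohepta-1,4-dien-2-yl}-1-methyl-2-oxo-7-oxabicyclo[4.1.0]heptan-3-yl 3-methylbutanoate | C=C(C(=O)/C=C/C(C)(C)OOC(C)(C)OC)[C@@H]1C[C@@H]2O[C@]2(C)C(=O)[C@H]1OC(=O)CC(C)C
F7 | step 2 | (4R,5R)-5-{[(1R,2S,5R)-5-methyl-2-(propan-2-yl)cyclohexyl]oxy}-4-[1-(trimethylsilyl)ethenyl]oxolan-2-one | C[C@@H]1CC[C@H]([C@@H](C1)O[C@@H]2OC(=O)C[C@H]2C(=C)[Si](C)(C)C)C(C)C
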